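The numbers of this flask are assumed; what happens was integrated by code.

The tempting reading of this scheme is that substrate, standing in the rate of the step that burns target, sets the loss by its own level. Yet the catalytic turnover can be first order in substrate too, and then substrate cancels from the ratio of the two.

    target ⇌ isomer of the product (K1 = 1.4, k1 = 4.5 × 10⁻⁶ s⁻¹)
    substrate + catalyst intermediate A → catalyst intermediate B (k2 = 0.18 M⁻¹ s⁻¹)
    reagent + free catalyst → catalyst intermediate A (k3 = 0.14 M⁻¹ s⁻¹)
    substrate + target → side product (k4 = 1.1 × 10⁻⁴ M⁻¹ s⁻¹)
    catalyst intermediate B ⇌ free catalyst + target (K5 = 0.061 M, k5 = 0.015 s⁻¹)

| setting | larch | oak | ash | elm |
|---|---|---|---|---|
| substrate | 0.10 M | 0.10 M | 0.10 M (fed, over 16.0 d) | 0.10 M |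
| reagent | 0.900 equiv | 0.900 equiv | 0.900 equiv | 0.900 equiv |
| free catalyst | 0.1 mol% | 0.1 mol% | 0.1 mol% | 0.1 mol% |
| time | 20 d | 20 d | 20 d |  |
| remark | a tube with plug flow, the mixed feed as stated, residence time 20 d | everything together in a closed stirred flask, run for 20 d | all but substrate at the start; substrate goes in evenly over 16.0 d, the run ends at 20 d | one stirred flow tank at steady state, fed with the mixture as stated, mean residence time 20 d |

1. the set-up with the highest amount of target at the outlet or at the end, in percent of the substrate put in ("none" if the first two lie within 2 percentage points) (larch / oak / ash / elm / none)
2. amount of target at the outlet or at the end, in percent of the substrate put in, larch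
3. amount of target at the outlet or at the end, in percent of the substrate put in, oak
4. amount of target at the outlet or at the end, in percent of the substrate put in, ash
5. amount of target at the outlet or at the end, in percent of the substrate put in, elm

- percentages count the substrate that a species holds: one side product counts as two
- the stated concentrations are those of everything mixed, before any reaction; amounts are the same in each set-up
- the feed brings no volume worth counting
- run time (larch): 20 d

My own reckoning follows the oak charge in slow motion. In the first instants the catalyst turns through two captures, free catalyst by reagent and catalyst intermediate A by substrate, followed by the release of target from catalyst intermediate B, which this reckoning leaves aside. These run equally fast at a balance concentration of substrate, S_b, which is the reagent concentration times the ratio of the reagent capture constant to the substrate capture constant, 0.0700 M at the charge. The substrate charge stands above it, so at the start more catalyst waits as free catalyst than as intermediate A, and the turnover leans towards zero order in substrate while the side step stays first order.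

Side-product events per turnover come out as Λ·y·w. Here y is target as a fraction of the charge and w is one plus substrate over S_b. Λ is the loss number, a selectivity factor: the side-step constant over the catalyst loading times the substrate capture constant, 0.611. The charge concentration does not appear in it.

In the middle of the run target and isomer relax with a half-life of 1.04 d, reckoned for ash, short against the 20 d. Target therefore holds one part in 2.40 of that pool.

At the end, turnovers and losses add up to the charge and their difference stays in the pool, which gives a quadratic for y once w is chosen. For oak I carry w at its charge value 2.43, so Λw is 1.48, and this gives 21.5%. Larch, a premixed plug, is the same flask in time: 21.5%. Ash is dosed, so as a rough choice I set w to one: substrate lies far under S_b early in the feed, but S_b falls with the reagent, so w climbs above one later in the feed, and this choice gives the estimate 29.1%. For elm I roughly take w midway, Λw 1.05, which gives 24.6%. My choice is ash.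

The forecast gives 22% for larch, 22% for oak, 28.5% for ash and 26% for elm, and names ash, on the ground that “Slow substrate feed and the stirred tank both hold substrate low, which suppresses the side reaction”. Its order is mine, though its elm stands higher than mine.

The simulation gives 21.1% for larch, 21.1% for oak, 30.2% for ash and 26.2% for elm, with ash the best.

Without its slow dosing, ash gives 21.1% instead of 30.2%, a part of the picture that dosing supplies. The largest single effect on target in ash, though not the whole reason, is the step from target to isomer of the product, both ways: with that step taken away, ash gives 58.0%. In ash the side product of 28.6% means 0.167 losses per turnover, beside Λ times the final target, 0.184. The neighbour of ash charged at 0.025 M keeps the same Λ, and its side product stands at 28.9%, level with ash, while 9.3% of its substrate remains unbound.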